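**Plan**

- Retrosynthesis: the C–Br bond, both tertiary alcohols and the A/B ring-fusion hydrogen lead back to tetracyclic dienone 15. Ring B is then cut at two bonds, CH2–C(CH3) (quaternary carbon shared by rings A and B) and quaternary bridgehead C–CH (the norbornane carbon that carries ring A), which also opens the norbornane. The remaining CH2–CH tether bond is a 1,6-Michael disconnection to cyclopentenone 5 and vinyl enone 8.
- Enabling feature: three carbons of ring B are the γ-CH2, β-C and α-C(CH3) of a 2-methylcyclohex-2-enone (ring A), a 1,3-bis-nucleophile as dienol ether and dienolate. The other three (bridgehead C, CH2, CH2) are a 1,3-bis-electrophile: the tertiary terminus of a cyclopentenyl cation and a CH2Cl carbon.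
- Forward: Pauson–Khand reaction and Stork–Danheiser sequence give the two enones; Michael union with O-silylation; CBS reduction and acetylation; one-flask cationic then anionic (3+3) annulation closes the norbornene and then ring B; enol triflate, exo hydration, hydroboration–oxidation, triflate-to-bromide exchange, methyl addition and hydrogen-atom-transfer hydrogenation finish the route.
- Stereochemistry: the only external source is the CBS reduction, which turns the two epimers at the tether-bearing carbon into separable diastereomers. That carbon controls the bridgehead, the adjacent CH and the methyl-bearing quaternary centre in the key step. The last four centres follow from the rigid tetracycle (exo oxymercuration, hydroboration anti to the angular methyl, equatorial methyl addition, axial H-atom delivery).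

Key step: step 8

Remark: the exocyclic dienol ether in 10–13 is drawn as one geometric isomer; its geometry should not matter, because that carbon becomes stereogenic only in step 8. Compounds 1, 2, 6 and 7 are taken as commercial.

**Route**

Step 1
Reactants: 1 3-methylbut-1-yne; 2 oxirane
Product: 3 5-methylhex-3-yn-1-ol
Conditions: n-butyllithium, THF, −78 °C; then 2, DMPU, −78 → 25 °C
Reagents that add atoms: none
Why: Opening of the epoxide by the lithium acetylide (alkynylation of an epoxide) adds the two carbons that become the CH2–CH2 unit of ring B.

Step 2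
Reactants: 3 5-methylhex-3-yn-1-ol
Product: 4 6-chloro-2-methylhex-3-yne
Conditions: PPh3, N-chlorosuccinimide, CH2Cl2, 0 → 25 °C
Reagents that add atoms: N-chlorosuccinimide O=C1CCC(=O)N1Cl
Why: Appel-type chlorination converts the primary alcohol into the chloride by SN2 and leaves the alkyne alone.

Step 3
Reactants: 4 6-chloro-2-methylhex-3-yne
Product: 5 3-(2-chloroethyl)-2-(propan-2-yl)cyclopent-2-en-1-one
Conditions: Co2(CO)8 (cat.), ethylene (30 bar), CO (10 bar), toluene, 120 °C
Reagents that add atoms: ethylene C=C; carbon monoxide [C-]#[O+]
Why: Intermolecular Pauson–Khand reaction, in which the bulkier isopropyl group of the unsymmetrical alkyne should end up α to the new carbonyl and the chloroethyl group β.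

Step 4
Reactants: 6 3-ethoxy-2-methylcyclohex-2-en-1-one; 7 vinylmagnesium bromide
Product: 8 3-ethenyl-2-methylcyclohex-2-en-1-one
Conditions: THF, 0 °C; then 1 M HCl, 25 °C
Reagents that add atoms: none
Why: Stork–Danheiser sequence: 1,2-addition to the vinylogous ester, then acid hydrolysis with carbonyl transposition, gives the 3-vinyl enone.

Step 5
Reactants: 5 3-(2-chloroethyl)-2-(propan-2-yl)cyclopent-2-en-1-one; 8 3-ethenyl-2-methylcyclohex-2-en-1-one
Product: 11 racemic silyl dienol ether enone, via lithium enolate 9 (not isolated), via lithium dienolate 10 (not isolated)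
Conditions: lithium diisopropylamide, THF, −78 °C; 8, DMPU, −78 → −40 °C; then t-BuMe2SiCl, −78 → −30 °C
Reagents that add atoms: tert-butyldimethylsilyl chloride CC(C)(C)[Si](C)(C)Cl
Why: Kinetic α′-deprotonation of the cyclopentenone, 1,6-Michael addition to the terminal carbon of the dienone (its β-carbon is fully substituted) and O-silylation of the resulting exocyclic dienolate should give the tethered enone, racemic at the new α′-centre.

Step 6
Reactants: 11 racemic silyl dienol ether enone
Product: 12 (1R,5R)-cis allylic alcohol
Conditions: (S)-Me-CBS oxazaborolidine (0.2 equiv), catecholborane, toluene, −78 °C; chromatographic separation from the trans-(1R,5S) alcohol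
Reagents that add atoms: none
Why: Corey–Bakshi–Shibata reduction under reagent control (alkenyl side as the large group) should give the 1R carbinol from both C-5 epimers, so they become separable diastereomers, and the cis-(1R,5R) alcohol (hydride anti to the side chain, the substrate-preferred sense) is kept.

Step 7
Reactants: 12 (1R,5R)-cis allylic alcohol
Product: 13 (1R,5R)-allylic acetate
Conditions: Ac2O, Et3N, DMAP (cat.), CH2Cl2, 0 °C
Reagents that add atoms: acetic anhydride CC(=O)OC(C)=O
Why: DMAP-catalysed acetylation turns the allylic hydroxyl into an ionizable leaving group without touching the silyl dienol ether.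

Step 8
Reactants: 13 (1R,5R)-allylic acetate
Product: 15 tetracyclic dienone, via chloroethyl norbornene enone 14 (not isolated)
Conditions: Me3SiOTf (0.2 equiv), 2,6-di-tert-butylpyridine, toluene, −60 → −20 °C; then potassium tert-butoxide, t-BuOH–THF, same flask, −20 → 50 °C
Reagents that add atoms: none
Why: Me3SiOTf ionizes the allylic acetate to a cyclopentenyl (allyl) cation whose tertiary terminus is captured by the γ-carbon of the tethered 1-silyloxydiene with loss of the silyl group, and potassium tert-butoxide then deprotonates the regenerated 2-methylcyclohexenone at its ring γ-CH2 so that the α-carbon of the dienolate displaces the primary chloride. The closest known reaction types are an allyl-cation-initiated cation–olefin cyclization terminated by an enol silane (vinylogous Mukaiyama-type alkylation) and the deconjugative α-alkylation of an enone dienolate, run here in one flask as a formal (3+3) annulation. The norbornene closes by 5-exo attack on the allyl cation, bridging the cyclopentene 1,3, and ring B closes 6-exo-tet. The quaternary bridgehead is fixed by the C-5 stereocentre because the two-atom tether reaches only one face of the planar cation, the adjacent CH centre by the exo placement of ring A away from the isopropyl-bearing bridge, and the methyl-bearing quaternary centre by a chair-like transition state for ring B in which the chain reaches only one face of the dienolate. The step needs γ- and not α-attack of the dienol ether, bonding at the tertiary allyl terminus, and deprotonation at the ring CH2 and not at the hindered norbornyl CH. These should be secured by the larger γ-coefficient of 1-silyloxydienes, by charge concentration at the more substituted terminus together with ring size (α-attack there would need a seven-membered ring), and by the strain of a tetrasubstituted exocyclic dienolate.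

Step 9
Reactants: 15 tetracyclic dienone
Product: 16 enol triflate
Conditions: KN(SiMe3)2, THF, −78 °C; then PhNTf2, −78 → 0 °C
Reagents that add atoms: N-phenylbis(trifluoromethanesulfonimide) O=S(=O)(N(c1ccccc1)S(=O)(=O)C(F)(F)F)C(F)(F)F
Why: Enolization can occur only toward the single α-CH2 (the other α-carbon is quaternary), and O-triflation gives the enol triflate that masks the ketone and later becomes the C–Br carbon.

Step 10
Reactants: 16 enol triflate
Product: 18 exo tertiary alcohol, via organomercurial 17 (not isolated)
Conditions: Hg(OAc)2, THF–H2O, 0 → 25 °C; then NaBH4, aq. NaOH, 0 °C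
Reagents that add atoms: water O
Why: Oxymercuration–demercuration should select the strained trisubstituted norbornene over the hindered ring-A alkene and the electron-poor enol triflate, and Markovnikov exo attack without cationic rearrangement places the hydroxyl exo and the isopropyl group endo.

Step 11
Reactants: 18 exo tertiary alcohol
Product: 20 diol, via alkylborane 19 (not isolated)
Conditions: BH3·THF, THF, 0 → 25 °C; then 30% H2O2, aq. NaHCO3, 0 °C
Reagents that add atoms: hydrogen peroxide OO
Why: Hydroboration–oxidation should add borane from the face opposite the angular methyl group, giving the ring-fusion hydrogen trans to that methyl and oxygen at the secondary carbon, while the enol triflate stays inert.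

Step 12
Reactants: 20 diol
Product: 21 hydroxy ketone
Conditions: Dess–Martin periodinane, NaHCO3, CH2Cl2, 25 °C
Reagents that add atoms: none
Why: Dess–Martin oxidation converts only the secondary alcohol; the tertiary alcohol and the enol triflate do not react.

Step 13
Reactants: 21 hydroxy ketone
Product: 22 alkenyl bromide ketone
Conditions: Ni(cod)2, i.e. bis(cycloocta-1,5-diene)nickel (10 mol %), LiBr, DMA–THF, 25 °C
Reagents that add atoms: lithium bromide [Li+].[Br-]
Why: Nickel-catalysed triflate-to-bromide exchange of an enol triflate (oxidative addition to zerovalent nickel, halide exchange, reductive elimination) should give the alkenyl bromide with the double bond unmoved.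

Step 14
Reactants: 22 alkenyl bromide ketone
Product: 23 alkenyl bromide diol
Conditions: MeMgBr, CeCl3, THF, −78 °C
Reagents that add atoms: methylmagnesium bromide C[Mg]Br
Why: Organocerium addition suppresses enolization, and because the angular methyl group blocks the axial trajectory the methyl group should enter equatorially, leaving the new hydroxyl axial and cis to the angular methyl.

Step 15
Reactants: 23 alkenyl bromide diol
Product: 24 CNP0362628.1 (target)
Conditions: Mn(dpm)3, i.e. tris(2,2,6,6-tetramethylheptane-3,5-dionato)manganese (cat.), PhSiH3, t-BuOOH, i-PrOH, 25 °C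
Reagents that add atoms: none
Why: Mukaiyama-type metal-hydride hydrogen-atom-transfer hydrogenation tolerates the C–Br bond: H• adds to the CH terminus and the α-bromo radical should be quenched by axial hydrogen delivery from the face opposite the angular methyl, giving the equatorial bromide.

**Compound list**

1 | 3-methylbut-1-yne | CC(C)C#C | starting material
2 | oxirane | C1CO1 | starting material
3 | 5-methylhex-3-yn-1-ol | CC(C)C#CCCO | intermediate
4 | 6-chloro-2-methylhex-3-yne | CC(C)C#CCCCl | intermediate
5 | 3-(2-chloroethyl)-2-(propan-2-yl)cyclopent-2-en-1-one | CC(C)C1=C(CCCl)CCC1=O | intermediate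
6 | 3-ethoxy-2-methylcyclohex-2-en-1-one | CCOC1=C(C)C(=O)CCC1 | starting material
7 | vinylmagnesium bromide | C=C[Mg]Br | starting material
8 | 3-ethenyl-2-methylcyclohex-2-en-1-one | C=CC1=C(C)C(=O)CCC1 | intermediate
9 | lithium 4-(2-chloroethyl)-5-(propan-2-yl)cyclopenta-1,4-dien-1-olate (kinetic α′-enolate of 5, not isolated) | CC(C)C1=C(CCCl)CC=C1[O-].[Li+] | intermediate
10 | lithium exocyclic dienolate of the 1,6-adduct of 9 and 8 (racemic, not isolated) | CC(C)C1=C(CCCl)CC(C/C=C2\CCCC([O-])=C2C)C1=O.[Li+] | intermediate
11 | racemic 5-{(2E)-2-[3-(tert-butyldimethylsilyloxy)-2-methylcyclohex-2-en-1-ylidene]ethyl}-3-(2-chloroethyl)-2-(propan-2-yl)cyclopent-2-en-1-one | CC(C)C1=C(CCCl)CC(C/C=C2\CCCC(O[Si](C)(C)C(C)(C)C)=C2C)C1=O | intermediate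
12 | (1R,5R)-5-{(2E)-2-[3-(tert-butyldimethylsilyloxy)-2-methylcyclohex-2-en-1-ylidene]ethyl}-3-(2-chloroethyl)-2-(propan-2-yl)cyclopent-2-en-1-ol (hydroxyl and side chain cis) | CC(C)C1=C(CCCl)C[C@@H](C/C=C2\CCCC(O[Si](C)(C)C(C)(C)C)=C2C)[C@H]1O | intermediate
13 | acetate of 12, (1R,5R) | CC(C)C1=C(CCCl)C[C@@H](C/C=C2\CCCC(O[Si](C)(C)C(C)(C)C)=C2C)[C@H]1OC(C)=O | intermediate
14 | 3-[1-(2-chloroethyl)-2-(propan-2-yl)bicyclo[2.2.1]hept-2-en-6-exo-yl]-2-methylcyclohex-2-en-1-one, configuration as in the SMILES (not isolated) | CC(C)C1=C[C@@H]2C[C@@H](C3=C(C)C(=O)CCC3)[C@@]1(CCCl)C2 | intermediate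
15 | tetracyclic dienone: 14 with ring B closed between the bridgehead CH2CH2 chain and the cyclohexenone α-carbon (now a methyl-bearing quaternary centre next to the ketone); ring-A double bond at the ring-fusion carbon (β,γ to the ketone); 2-isopropylnorbornene retained | CC(C)C1=C[C@@H]2C[C@H]3C=4[C@](C)(CC[C@@]31C2)C(=O)CCC4 | intermediate
16 | enol triflate of 15 (C=C toward the ring-A CH2, OTf on the former carbonyl carbon) | CC(C)C1=C[C@@H]2C[C@H]3C=4[C@](C)(CC[C@@]31C2)C(OS(=O)(=O)C(F)(F)F)=CCC4 | intermediate
17 | exo-acetoxymercurio exo-alcohol from oxymercuration of the norbornene of 16 (not isolated) | CC(C)[C@]1(O)[C@@H]([Hg]OC(C)=O)[C@@H]2C[C@H]3C=4[C@](C)(CC[C@@]31C2)C(OS(=O)(=O)C(F)(F)F)=CCC4 | intermediate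
18 | exo tertiary alcohol (isopropyl endo) with ring-A alkene and enol triflate | CC(C)[C@]1(O)C[C@@H]2C[C@H]3C=4[C@](C)(CC[C@@]31C2)C(OS(=O)(=O)C(F)(F)F)=CCC4 | intermediate
19 | alkylborane from hydroboration of 18, boron on the secondary ring-A carbon, tertiary hydroxyl as its borinate (not isolated) | CC(C)[C@]1(OB)C[C@@H]2C[C@H]3[C@H]4[C@](C)(CC[C@@]31C2)C(OS(=O)(=O)C(F)(F)F)=CC[C@@H]4B | intermediate
20 | diol: trans A/B ring fusion, equatorial secondary hydroxyl in ring A, exo tertiary alcohol, enol triflate | CC(C)[C@]1(O)C[C@@H]2C[C@H]3[C@H]4[C@](C)(CC[C@@]31C2)C(OS(=O)(=O)C(F)(F)F)=CC[C@@H]4O | intermediate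
21 | hydroxy ketone (ring-A ketone next to the ring-fusion CH), enol triflate | CC(C)[C@]1(O)C[C@@H]2C[C@H]3[C@H]4[C@](C)(CC[C@@]31C2)C(OS(=O)(=O)C(F)(F)F)=CCC4=O | intermediate
22 | alkenyl bromide ketone | CC(C)[C@]1(O)C[C@@H]2C[C@H]3[C@H]4[C@](C)(CC[C@@]31C2)C(Br)=CCC4=O | intermediate
23 | alkenyl bromide diol (axial tertiary hydroxyl cis to the angular methyl) | CC(C)[C@]1(O)C[C@@H]2C[C@H]3[C@H]4[C@](C)(CC[C@@]31C2)C(Br)=CC[C@@]4(C)O | intermediate
24 | CNP0362628.1 | CC(C)[C@]1(O)C[C@@H]2C[C@H]3[C@H]4[C@](C)(CC[C@@]31C2)[C@@H](Br)CC[C@@]4(C)O | target

**Count and risks**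

Total step count: 15. Longest linear sequence: 14 steps (steps 1–3 and 5–15).

Steps most likely to fail:

1. Step 8. The allyl cation may lose a proton to give a cyclopentadiene, or bonding may occur at the α-carbon of the dienol ether or at the secondary allyl terminus. Fallback (Michael acceptor in place of the allyl cation): set out from 12. Dess–Martin oxidation returns the enone, now as the single (5R) enantiomer of 11, F1. A Me3SiOTf-catalysed intramolecular vinylogous Mukaiyama–Michael addition (dienol ether γ-carbon onto the cyclopentenone β-carbon; no base, so C-5 is not epimerized) should give the norbornane silyl enol ether F2. Potassium tert-butoxide (desilylation, then dienolate α-alkylation by the chloride) followed by PhNTf2 traps the norbornanone enolate as the tetracyclic enol triflate F3. Pd(OAc)2, PPh3, HCO2H and Et3N reduce the triflate and the route is rejoined at 15.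

2. Step 5. Competing 1,2-addition, proton transfer between the two enolizable enone units and intramolecular Michael addition before silylation are all possible. Fallback (Lewis-acid Mukaiyama–Michael addition in place of the lithium enolate): set out from 5. Lithium diisopropylamide and t-BuMe2SiCl give the 2-silyloxycyclopentadiene F4, kept cold. Catalytic t-BuMe2SiOTf in CH2Cl2 at −78 °C with 8 should effect 1,6-addition with silyl transfer to the ring-A oxygen; the reaction is quenched cold and rejoins at 11.

3. Step 6. Reagent control may be incomplete and the C-5 epimers poorly differentiated. Fallback (resolution through diastereomeric esters): set out from 11. i-Bu2AlH in toluene at −78 °C should give the racemic cis alcohol, that is 12 together with its enantiomer F5. Esterification with (S)-O-methylmandelic acid (DCC, DMAP) gives the diastereomeric esters F6 (from 12) and F7 (from F5), which are separated. Reductive cleavage of F6 with i-Bu2AlH returns to the route at 12.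

**Further compounds**

F1 | step 8 | (5R)-enantiomer of enone 11 | CC(C)C1=C(CCCl)C[C@@H](C/C=C2\CCCC(O[Si](C)(C)C(C)(C)C)=C2C)C1=O
F2 | step 8 | norbornane tert-butyldimethylsilyl enol ether (OSi on the carbon between the isopropyl-bearing alkene carbon and the CH bridgehead) with exo 2-methyl-3-oxocyclohexenyl and bridgehead 2-chloroethyl | CC(C)C1=C(O[Si](C)(C)C(C)(C)C)[C@@H]2C[C@@H](C3=C(C)C(=O)CCC3)[C@@]1(CCCl)C2
F3 | step 8 | tetracyclic keto enol triflate (triflate on the norbornene, ring-A ketone free) | CC(C)C1=C(OS(=O)(=O)C(F)(F)F)[C@@H]2C[C@H]3C=4[C@](C)(CC[C@@]31C2)C(=O)CCC4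
F4 | step 5 | tert-butyl{[4-(2-chloroethyl)-5-(propan-2-yl)cyclopenta-1,4-dien-1-yl]oxy}dimethylsilane | CC(C)C1=C(CCCl)CC=C1O[Si](C)(C)C(C)(C)C
F5 | step 6 | (1S,5S)-enantiomer of alcohol 12 | CC(C)C1=C(CCCl)C[C@H](C/C=C2\CCCC(O[Si](C)(C)C(C)(C)C)=C2C)[C@@H]1O
F6 | step 6 | (S)-O-methylmandelate of 12 | CC(C)C1=C(CCCl)C[C@@H](C/C=C2\CCCC(O[Si](C)(C)C(C)(C)C)=C2C)[C@H]1OC(=O)[C@@H](OC)c1ccccc1
F7 | step 6 | (S)-O-methylmandelate of F5 | CC(C)C1=C(CCCl)C[C@H](C/C=C2\CCCC(O[Si](C)(C)C(C)(C)C)=C2C)[C@@H]1OC(=O)[C@@H](OC)c1ccccc1
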